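With germacrane numbering (C1=C10, C3–OAng, C4=C5, C6–OAc, C7–iPr), the C2 methylene lies between the oxygenated C3 and the vinylic C1. At the ketone level of C3 it is the α′-carbon of a Z-enone, so the ten-membered ring is closed at C2–C1 by palladium-catalysed α-alkenylation: a tin dienolate, released from a silyl dienol ether, couples with the E-vinyl bromide at C1. One operation forms the ring and the skipped C10=C1–C2–C3(=O)–C4=C5 array with both alkene geometries preset. The acyclic precursor carries C6 and C7 from one anti-selective allylboration; reagent-controlled reduction then sets C3 before angeloylation.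

Key step: step 12

Assumption: but-2-ynal, (+)-B-methoxydiisopinocampheylborane (from (−)-α-pinene) and angelic acid are bought as such; the germacrane ring numbering above is used for the carbons of all intermediates.

Step 1
Reactants: 1 (E)-4-methylpent-2-ene; 2 but-2-ynal
Product: 6 (3R,4R)-3-(propan-2-yl)hept-1-en-5-yn-4-ol, via allylpotassium 3 (not isolated), via allylborane 4 (not isolated), via borinate 5 (not isolated)
Conditions: 1, n-BuLi, KOtBu, THF, −78 to −50 °C; (+)-Ipc2BOMe, −78 °C; BF3·OEt2; 2, −78 °C; then NaOH, H2O2, 0 °C to rt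
Reagents that add atoms: none
Why: Brown-type asymmetric allylboration, in which kinetic metalation of the allylic methyl group keeps the E geometry, the chair transition state of the E-allylborane sets C6 and C7 anti, and the (+)-Ipc2B group should direct attack to the re face of the ynal to give C6 (R).

Step 2
Reactants: 6 (3R,4R)-3-(propan-2-yl)hept-1-en-5-yn-4-ol
Product: 7 (3R,4R)-4-(tert-butyldimethylsilyloxy)-3-(propan-2-yl)hept-1-en-5-yne
Conditions: TBSOTf, 2,6-lutidine, CH2Cl2, 0 °C
Reagents that add atoms: tert-butyldimethylsilyl triflate CC(C)(C)[Si](C)(C)OS(=O)(=O)C(F)(F)F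
Why: Silylation of the hindered secondary propargylic alcohol with the silyl triflate masks the C6 oxygen, which would otherwise cyclise onto C9 in step 5.

Step 3
Reactants: 7 (3R,4R)-4-(tert-butyldimethylsilyloxy)-3-(propan-2-yl)hept-1-en-5-yne
Product: 9 (3S,4R)-4-(tert-butyldimethylsilyloxy)-3-(propan-2-yl)hept-5-yn-1-ol, via alkylborane 8 (not isolated)
Conditions: 9-BBN, THF, 0 °C to rt; then NaOH, H2O2, 0 °C
Reagents that add atoms: hydrogen peroxide OO
Why: Anti-Markovnikov hydroboration–oxidation, in which 9-BBN should take the monosubstituted alkene (C8=C9) well before the hindered internal alkyne and places oxygen on C9.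

Step 4
Reactants: 9 (3S,4R)-4-(tert-butyldimethylsilyloxy)-3-(propan-2-yl)hept-5-yn-1-ol
Product: 10 (4R,5S)-4-(tert-butyldimethylsilyloxy)-7-iodo-5-(propan-2-yl)hept-2-yne
Conditions: I2, PPh3, imidazole, CH2Cl2, 0 °C
Reagents that add atoms: iodine II
Why: Appel-type iodination of the unhindered primary alcohol gives the C9 iodide under neutral conditions that leave the silyl ether and the alkyne alone.

Step 5
Reactants: 10 (4R,5S)-4-(tert-butyldimethylsilyloxy)-7-iodo-5-(propan-2-yl)hept-2-yne
Product: 11 (5S,6R)-6-(tert-butyldimethylsilyloxy)-5-(propan-2-yl)nona-1,7-diyne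
Conditions: LiC≡CH·H2NCH2CH2NH2, DMSO, rt
Reagents that add atoms: lithium acetylide (ethylenediamine complex) [Li+].[C-]#C
Why: SN2 alkylation of the acetylide at the primary iodide adds C10 and C1 as a terminal alkyne.

Step 6
Reactants: 11 (5S,6R)-6-(tert-butyldimethylsilyloxy)-5-(propan-2-yl)nona-1,7-diyne
Product: 13 (1E,5S,6R)-1-bromo-6-(tert-butyldimethylsilyloxy)-2-methyl-5-(propan-2-yl)non-1-en-7-yne, via alkenylalane 12 (not isolated)
Conditions: Me3Al, Cp2ZrCl2, CH2Cl2, 0 °C to rt; then NBS, THF, −78 to 0 °C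
Reagents that add atoms: trimethylaluminium C[Al](C)C; N-bromosuccinimide O=C1CCC(=O)N1Br
Why: Negishi zirconium-catalysed carboalumination adds methyl (to C10) and aluminium (to C1) syn across the terminal alkyne only, and bromodealumination with retention fixes the E geometry of C1=C10.

Step 7
Reactants: 13 (1E,5S,6R)-1-bromo-6-(tert-butyldimethylsilyloxy)-2-methyl-5-(propan-2-yl)non-1-en-7-yne
Product: 14 (4R,5S,8E)-9-bromo-8-methyl-5-(propan-2-yl)non-8-en-2-yn-4-ol
Conditions: Bu4NF, THF, 0 °C to rt
Reagents that add atoms: none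
Why: Fluoride desilylation frees the propargylic hydroxyl needed to direct the next step.

Step 8
Reactants: 14 (4R,5S,8E)-9-bromo-8-methyl-5-(propan-2-yl)non-8-en-2-yn-4-ol
Product: 16 (2Z,4R,5S,8E)-9-bromo-2-iodo-8-methyl-5-(propan-2-yl)nona-2,8-dien-4-ol, via cyclic alanate 15 (not isolated)
Conditions: NaAlH2(OCH2CH2OMe)2, THF, 0 °C to rt; EtOAc, −78 °C; then I2, THF, −78 to 0 °C
Reagents that add atoms: iodine II
Why: Hydroxyl-directed trans-hydroalumination of the propargylic alcohol puts aluminium on C4 cis to C6, and iodinolysis with retention gives the Z-iodoalkene that fixes the C4=C5 geometry.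

Step 9
Reactants: 16 (2Z,4R,5S,8E)-9-bromo-2-iodo-8-methyl-5-(propan-2-yl)nona-2,8-dien-4-ol
Product: 17 (2Z,4R,5S,8E)-9-bromo-2-iodo-8-methyl-5-(propan-2-yl)nona-2,8-dien-4-yl acetate
Conditions: Ac2O, pyridine, DMAP (cat.), CH2Cl2, 0 °C to rt
Reagents that add atoms: acetic anhydride CC(=O)OC(C)=O
Why: Acetylation installs the final C6 ester before the ketone is unveiled, which prevents hemiketal and furan formation from a free Z-γ-hydroxy enone.

Step 10
Reactants: 17 (2Z,4R,5S,8E)-9-bromo-2-iodo-8-methyl-5-(propan-2-yl)nona-2,8-dien-4-yl acetate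
Product: 19 (3Z,5R,6S,9E)-10-bromo-3,9-dimethyl-2-oxo-6-(propan-2-yl)deca-3,9-dien-5-yl acetate, via ethoxydiene 18 (not isolated)
Conditions: CH2=C(OEt)SnBu3, Cu(O2CC4H3S) (copper thiophene-2-carboxylate), NMP, 0 °C to rt; then 1 M HCl, THF, 0 °C
Reagents that add atoms: tributyl(1-ethoxyvinyl)stannane C=C(OCC)[Sn](CCCC)(CCCC)CCCC; water O
Why: A copper-mediated Stille-type coupling should react at the C4 iodide only (the vinyl bromide is inert and no zerovalent palladium is present to ionise the allylic acetate) with retention of the Z geometry, and mild acid hydrolysis of the enol ether gives the methyl ketone (C3, C2).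

Step 11
Reactants: 19 (3Z,5R,6S,9E)-10-bromo-3,9-dimethyl-2-oxo-6-(propan-2-yl)deca-3,9-dien-5-yl acetate
Product: 20 (3Z,5R,6S,9E)-10-bromo-3,9-dimethyl-6-(propan-2-yl)-2-(trimethylsilyloxy)deca-1,3,9-trien-5-yl acetate
Conditions: LiN(SiMe3)2, Me3SiCl, THF, −78 °C; non-aqueous work-up, used crude
Reagents that add atoms: chlorotrimethylsilane C[Si](C)(C)Cl
Why: Kinetic α′-deprotonation of the methyl ketone (more acidic than the acetate) with in situ silylation gives the cross-conjugated silyl dienol ether without touching C4=C5.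

Step 12
Reactants: 20 (3Z,5R,6S,9E)-10-bromo-3,9-dimethyl-6-(propan-2-yl)-2-(trimethylsilyloxy)deca-1,3,9-trien-5-yl acetate
Product: 22 (1(10)E,4Z,6R,7S)-6-acetoxygermacra-1(10),4-dien-3-one, via tin dienolate 21 (not isolated)
Conditions: Pd2(dba)3 (5 mol %), P(t-Bu)3 (20 mol %), Bu3SnF (1.5 equiv), toluene, 80 °C, syringe-pump addition of 20, final 1 mM
Reagents that add atoms: none
Why: Fluoride transfer from Bu3SnF turns the enol silane into tin dienolate 21, the E-vinyl bromide adds oxidatively to zerovalent palladium, transmetalation gives a C2-bound palladium enolate, and reductive elimination forms the C2–C1 bond. The closest known reaction type is the palladium-catalysed α-arylation and α-alkenylation of ketone enol silanes through tin enolates (an enolate cross-coupling of the Migita–Kosugi–Stille family), which is known intramolecularly for smaller rings with alkali enolates. The ten-membered carbocycle is closed end to end by reductive elimination from an eleven-membered palladacycle, a direct macrocyclisation to which exo and endo modes do not apply. No stereocentre is created: C1=C10 keeps the E geometry of the vinyl bromide, C4=C5 keeps the Z geometry of the dienolate, and C6 and C7 are untouched. The step needs ring closure to outrun oligomerisation (slow addition, high dilution, the cis bend at C4=C5 bringing the chain ends together), C-alkenylation at C2 only (the dienolate is nucleophilic at its terminal carbon and the palladium enolate has no β-hydrogen), and survival of the acetate and of the skipped enone (neutral fluoride conditions, no alkoxide base).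

Step 13
Reactants: 22 (1(10)E,4Z,6R,7S)-6-acetoxygermacra-1(10),4-dien-3-one
Product: 24 (1(10)E,3S,4Z,6R,7S)-6-acetoxygermacra-1(10),4-dien-3-ol, via borate ester 23 (not isolated)
Conditions: (R)-2-methyl-CBS-oxazaborolidine, catecholborane, toluene, −78 °C; aqueous NaHCO3 work-up
Reagents that add atoms: none
Why: Corey–Bakshi–Shibata reduction, in which the α-methylalkenyl arm (C4) acts as the large group and the C2 methylene as the small one, so the (R)-catalyst should deliver hydride to give the 3S alcohol under reagent control without touching the acetate or the alkenes.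

Step 14
Reactants: 24 (1(10)E,3S,4Z,6R,7S)-6-acetoxygermacra-1(10),4-dien-3-ol; 25 angelic acid
Product: 28 (1(10)E,3S,4Z,6R,7S)-6-acetoxy-3-angeloyloxygermacra-1(10),4-diene (CNP0306415.1), via mixed anhydride 26 (not isolated), via lithium alkoxide 27 (not isolated)
Conditions: 25, 2,4,6-trichlorobenzoyl chloride, Et3N, toluene, rt; 24, LiN(SiMe3)2, THF, −78 °C; combine, −78 to −20 °C; NH4Cl work-up
Reagents that add atoms: none
Why: Yamaguchi-type mixed-anhydride acylation, in which the lithium alkoxide attacks the unhindered angeloyl carbonyl of 26 at low temperature, which should avoid Z-to-E isomerisation to the tiglate, acetate migration and anionic oxy-Cope ring contraction, while C3 keeps its configuration.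

Compound list
1 | (E)-4-methylpent-2-ene | C/C=C/C(C)C | starting material
2 | but-2-ynal | CC#CC=O | starting material
3 | (E)-4-methylpent-2-enylpotassium (formed in situ) | [K+].[CH2-]/C=C/C(C)C | intermediate
4 | B-[(E)-4-methylpent-2-enyl]bis(isopinocampheyl)borane, Ipc groups configured as in (+)-isopinocampheol (formed in situ) | CC(C)/C=C/CB([C@H]1C[C@H]2C[C@@H]([C@@H]1C)C2(C)C)[C@H]1C[C@H]2C[C@@H]([C@@H]1C)C2(C)C | intermediate
5 | bis(isopinocampheyl)borinate of 6, boron on the C4 oxygen (formed in situ) | C=C[C@@H](C(C)C)[C@@H](OB([C@H]1C[C@H]2C[C@@H]([C@@H]1C)C2(C)C)[C@H]1C[C@H]2C[C@@H]([C@@H]1C)C2(C)C)C#CC | intermediate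
6 | (3R,4R)-3-(propan-2-yl)hept-1-en-5-yn-4-ol | C=C[C@@H](C(C)C)[C@@H](O)C#CC | intermediate
7 | (3R,4R)-4-(tert-butyldimethylsilyloxy)-3-(propan-2-yl)hept-1-en-5-yne | C=C[C@@H](C(C)C)[C@@H](O[Si](C)(C)C(C)(C)C)C#CC | intermediate
8 | B-alkyl-9-borabicyclo[3.3.1]nonane from 7, boron on the terminal carbon of the former vinyl group (formed in situ) | C1CC2CCCC(C1)B2CC[C@@H](C(C)C)[C@@H](O[Si](C)(C)C(C)(C)C)C#CC | intermediate
9 | (3S,4R)-4-(tert-butyldimethylsilyloxy)-3-(propan-2-yl)hept-5-yn-1-ol | OCC[C@@H](C(C)C)[C@@H](O[Si](C)(C)C(C)(C)C)C#CC | intermediate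
10 | (4R,5S)-4-(tert-butyldimethylsilyloxy)-7-iodo-5-(propan-2-yl)hept-2-yne | ICC[C@@H](C(C)C)[C@@H](O[Si](C)(C)C(C)(C)C)C#CC | intermediate
11 | (5S,6R)-6-(tert-butyldimethylsilyloxy)-5-(propan-2-yl)nona-1,7-diyne | C#CCC[C@@H](C(C)C)[C@@H](O[Si](C)(C)C(C)(C)C)C#CC | intermediate
12 | (E)-alkenyl(dimethyl)alane from 11, methyl on C10 and AlMe2 on C1, cis to each other (formed in situ) | C[Al](C)/C=C(\C)CC[C@@H](C(C)C)[C@@H](O[Si](C)(C)C(C)(C)C)C#CC | intermediate
13 | (1E,5S,6R)-1-bromo-6-(tert-butyldimethylsilyloxy)-2-methyl-5-(propan-2-yl)non-1-en-7-yne | Br/C=C(\C)CC[C@@H](C(C)C)[C@@H](O[Si](C)(C)C(C)(C)C)C#CC | intermediate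
14 | (4R,5S,8E)-9-bromo-8-methyl-5-(propan-2-yl)non-8-en-2-yn-4-ol | Br/C=C(\C)CC[C@@H](C(C)C)[C@@H](O)C#CC | intermediate
15 | sodium cyclic alkenyl(alkoxy)alanate from 14, five-membered ring Al–O–C6–C5=C4, two 2-methoxyethoxy groups on Al (formed in situ) | [Na+].COCCO[Al-]1(OCCOC)O[C@H]([C@H](C(C)C)CC/C(C)=C/Br)C=C1C | intermediate
16 | (2Z,4R,5S,8E)-9-bromo-2-iodo-8-methyl-5-(propan-2-yl)nona-2,8-dien-4-ol | Br/C=C(\C)CC[C@@H](C(C)C)[C@@H](O)/C=C(/C)I | intermediate
17 | (2Z,4R,5S,8E)-9-bromo-2-iodo-8-methyl-5-(propan-2-yl)nona-2,8-dien-4-yl acetate | Br/C=C(\C)CC[C@@H](C(C)C)[C@@H](OC(C)=O)/C=C(/C)I | intermediate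
18 | (3Z,5R,6S,9E)-10-bromo-2-ethoxy-3,9-dimethyl-6-(propan-2-yl)deca-1,3,9-trien-5-yl acetate (formed in situ) | Br/C=C(\C)CC[C@@H](C(C)C)[C@@H](OC(C)=O)/C=C(/C)C(=C)OCC | intermediate
19 | (3Z,5R,6S,9E)-10-bromo-3,9-dimethyl-2-oxo-6-(propan-2-yl)deca-3,9-dien-5-yl acetate | Br/C=C(\C)CC[C@@H](C(C)C)[C@@H](OC(C)=O)/C=C(/C)C(C)=O | intermediate
20 | (3Z,5R,6S,9E)-10-bromo-3,9-dimethyl-6-(propan-2-yl)-2-(trimethylsilyloxy)deca-1,3,9-trien-5-yl acetate | Br/C=C(\C)CC[C@@H](C(C)C)[C@@H](OC(C)=O)/C=C(/C)C(=C)O[Si](C)(C)C | intermediate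
21 | O-tributylstannyl dienolate corresponding to 20 (formed in situ) | Br/C=C(\C)CC[C@@H](C(C)C)[C@@H](OC(C)=O)/C=C(/C)C(=C)O[Sn](CCCC)(CCCC)CCCC | intermediate
22 | (1(10)E,4Z,6R,7S)-6-acetoxygermacra-1(10),4-dien-3-one | O=C1C/C=C(\C)CC[C@@H](C(C)C)[C@@H](OC(C)=O)/C=C\1C | intermediate
23 | catecholborate ester of 24 at the C3 oxygen (formed in situ) | c1ccc2OB(O[C@H]3C/C=C(\C)CC[C@@H](C(C)C)[C@@H](OC(C)=O)/C=C\3C)Oc2c1 | intermediate
24 | (1(10)E,3S,4Z,6R,7S)-6-acetoxygermacra-1(10),4-dien-3-ol | O[C@H]1C/C=C(\C)CC[C@@H](C(C)C)[C@@H](OC(C)=O)/C=C\1C | intermediate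
25 | angelic acid, (Z)-2-methylbut-2-enoic acid | C/C=C(/C)C(=O)O | starting material
26 | angelic 2,4,6-trichlorobenzoic anhydride (formed in situ) | C/C=C(/C)C(=O)OC(=O)c1c(Cl)cc(Cl)cc1Cl | intermediate
27 | lithium alkoxide of 24 (formed in situ) | [Li+].[O-][C@H]1C/C=C(\C)CC[C@@H](C(C)C)[C@@H](OC(C)=O)/C=C\1C | intermediate
28 | (1(10)E,3S,4Z,6R,7S)-6-acetoxy-3-angeloyloxygermacra-1(10),4-diene, CNP0306415.1 | C/C=C(/C)C(=O)O[C@H]1C/C=C(\C)CC[C@@H](C(C)C)[C@@H](OC(C)=O)/C=C\1C | target

Total step count: 14. Longest linear sequence: 14 steps (1 to 28).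

Steps most likely to fail

1. Step 12 (ring closure). Reductive elimination through a medium-ring palladacycle may be slow. Oligomerisation, protodestannylation of the tin dienolate back to the open ketone, or ionisation of the allylic acetate by zerovalent palladium could then take over. The fallback sets out from 20 and returns at 22. Hydroboration of the terminal enol-ether alkene of 20 with 9-BBN (THF, 0 °C) should give the β-silyloxyalkylborane F1. An intramolecular B-alkyl Suzuki–Miyaura coupling with the vinyl bromide (PdCl2(dppf), AsPh3, K3PO4, DMF/THF/H2O, rt, high dilution) should then close the same C2–C1 bond and give the macrocyclic C3 silyl ether F2 as a mixture of C3 epimers. Mild acid (citric acid, MeOH) would free the epimeric alcohols F3, and Dess–Martin oxidation would converge both epimers on 22.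

2. Step 13 (C3 reduction). Facial selectivity may be poor or reversed if the conformation of the ten-membered ring, rather than the catalyst, decides which carbonyl face is open. The fallback sets out from 22 and returns at 28. A Luche reduction (NaBH4, CeCl3·7H2O, MeOH, −78 °C) would be run under substrate control. If hydride is delivered to the opposite face, the product is the 3R alcohol F4, which would be esterified with inversion by a Mitsunobu reaction with 25 (PPh3, DIAD, toluene, 0 °C) to give 28 directly. If substrate control instead favours the 3S alcohol, that product is 24 itself and step 14 follows unchanged.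

3. Step 1 (allylboration). The allylpotassium may lose its E geometry before it is trapped on boron, which would erode the anti relationship of C6 and C7, and facial control by the chiral borane may be weaker with an ynal. The fallback sets out from 1 (through 3) and 2 and returns at 6. Allylpotassium 3 would be quenched with 2-isopropoxy-4,4,5,5-tetramethyl-1,3,2-dioxaborolane to give the isolable (E)-allyl pinacol boronate F5, whose E purity can be secured before use. Allylboration of 2 catalysed by a chiral phosphoric acid ((R)-3,3′-bis(2,4,6-triisopropylphenyl)-1,1′-binaphthyl-2,2′-diyl hydrogen phosphate, toluene, −30 °C) should then proceed through the same chair transition state under catalyst control to the boronate adduct F6, and aqueous work-up would give 6.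

Further compounds
F1 | step 12 | B-alkyl-9-borabicyclo[3.3.1]nonane from 20, boron on C2, trimethylsilyloxy on C3 (C3 epimers) | Br/C=C(\C)CC[C@@H](C(C)C)[C@@H](OC(C)=O)/C=C(/C)C(CB1C2CCCC1CCC2)O[Si](C)(C)C
F2 | step 12 | (1(10)E,4Z,6R,7S)-6-acetoxy-3-(trimethylsilyloxy)germacra-1(10),4-diene, C3 epimers | C[Si](C)(C)OC1C/C=C(\C)CC[C@@H](C(C)C)[C@@H](OC(C)=O)/C=C\1C
F3 | step 12 | (1(10)E,4Z,6R,7S)-6-acetoxygermacra-1(10),4-dien-3-ol, C3 epimers | OC1C/C=C(\C)CC[C@@H](C(C)C)[C@@H](OC(C)=O)/C=C\1C
F4 | step 13 | (1(10)E,3R,4Z,6R,7S)-6-acetoxygermacra-1(10),4-dien-3-ol | O[C@@H]1C/C=C(\C)CC[C@@H](C(C)C)[C@@H](OC(C)=O)/C=C\1C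
F5 | step 1 | (E)-4,4,5,5-tetramethyl-2-(4-methylpent-2-en-1-yl)-1,3,2-dioxaborolane | CC(C)/C=C/CB1OC(C)(C)C(C)(C)O1
F6 | step 1 | pinacol boronate ester of 6 at the C4 oxygen | C=C[C@@H](C(C)C)[C@@H](OB1OC(C)(C)C(C)(C)O1)C#CC
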